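Atoms are labelled aN, the Nth non-hydrogen atom of the target SMILES (a1 = methoxy carbon … a35 = second methyl on a33).

## Analysis of the target

The target is a 6-6-6-7-6 pentacycle: ring A (a3, a4, a5, a6, a8, a33), ring B (a6, a8, a9, a10, a11, a32), ring C (a11, a13, a14, a30, a31, a32), seven-membered ring D (a14, a16, a17, a18, a26, a28, a30) and ring E (a18, a19, a22, a24, a25, a26). It has ten stereocentres: a3, a6, a8, a11, a14, a18, a22, a26, a30 and a32. In the west half the a6 methyl, a8–H, a32–H and the a11 methyl all lie on one face of ring B, so A/B and B/C are both cis-fused and syn to each other, and the a3 methoxy group is on that face too. In the east half C/D is trans-fused with the a14 hydroxyl cis to the a30–a28 bond, D/E is cis-fused (a18–H and the a26 methyl cis), and the a22 hydroxyl is cis to a28. The sensitive unit is the β-hydroxy ketone a14(OH)–a30–a28(=O), which can open ring C by retro-aldol or dehydrate; the a28 ketone is buried between quaternary a26 and tertiary a30. The difficulty lies in the medium ring, the quaternary carbons in and around it (a14, a26, a19) and the crowded all-cis ring B. The strategy rests on ring E: a26 is quaternary (methyl a27, acyl a28), sits para to oxygenated a22 and has a18 β to a22. That is the pattern of a 4-acyl-4-methylcyclohexa-2,5-dienone in which one enone arm has taken up a carbon, and the a17–a18 bond that does so also closes ring D.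

## Retrosynthetic reasoning

**Endgame (33 back to 28).** The a14 silyl ether, the a22 carbinol, the saturated a24–a25 bond and the two a19 methyls are all adjustments of one enone, so 33 is traced through 32, 31 and 30 to enedione 28. The only C–C bonds cut are the two a19–methyl bonds. They are cut here because a26 is quaternary, so the ring E enone of 28 can enolise only towards a19. The forward steps must alkylate a19 twice without touching the a30 methine, then reduce a22 and not a28.

**Key disconnection (28 back to 27).** The a17–a18 bond is cut. This removes ring D and both east-half stereocentres (a18, a26) and turns ring E into a symmetric cyclohexadienone with no stereocentre of its own. Cutting elsewhere in ring D (a28–a30 or a14–a16) would leave a26 to be made as an isolated quaternary stereocentre. The forward reaction must make a primary a17 radical from iodide 27 and have it add to one specific enone arm faster than it is reduced.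

**Ring C substituents (27 back to 15 and 19).** Functional-group changes lead from 27 through 26–21 to aldol 20. Then a14–a16 (addition of a vinyl nucleophile to the a14 ketone) and a28–a30 (aldol of ketone 15 with aldehyde 19) are cut. Both bonds radiate from the one carbonyl of 15, and the locked ring C chair with its axial a11 methyl should control both new centres. The forward steps must enolise a30 and not a13, and must add to a14 equatorially.

**Dienyl aldehyde (19 back to 16).** The methyl–carbon bond at the future a26 is cut, which returns to benzoic acid 16 through alcohol 18 and acid 17. A dearomatising reductive methylation gives the quaternary carbon and the skipped diene together. The diene tolerates the basic and hydridic steps and is oxidised to the dienone only after they are done.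

**a11 methyl (15 back to 14).** The a11–a12 bond is cut as a conjugate addition to enone 14. An octalone-type enone takes a methyl nucleophile cis to the ring-fusion hydrogen, which is the B/C relationship needed.

**Ring C from an arene (14 back to 12).** No C–C bond is cut. The enone of 14 is the hydrolysed reduction product of the anisole ring of 12 (via 13), so ring C can be carried as a robust aromatic ring through the ring A chemistry. The forward step must set a32 on protonation. The a3 ether of 12 comes from ketone 10 through alcohol 11 by a reagent-controlled reduction.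

**Ring A substituents (10 back to 8).** One a33–methyl bond is cut (enolate methylation of 9) and the a8–H and a33–H bonds are traced to hydrogenation of enone 8. Hydrogenation must precede the second methyl, because only the enone offers the face that leads to the cis A/B fusion.

**Ring A (8 back to 3 and 4, then 1).** The a8=a33 bond (aldol condensation of 7) and the a5–a6 bond (Michael addition of 3 to 4) are cut. This is a Robinson annulation, run through a chiral imine so that a6, the first stereocentre, is set absolutely. The C1 methyl of 3 comes from tetralone 1.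

## Alternatives that were turned down

**Alternative 1:** Ring E is disconnected at a19–a18 and a25–a26. In the forward direction a Lewis-acid-promoted Diels–Alder reaction between the hindered silyloxydiene A1 and the a26=a18 enone of cycloheptadienone A2 gives the cis-fused D/E bicycle A3. In its favour, the cis D/E fusion, quaternary a26, the a19 gem-dimethyl group and the a22 oxygen all arrive in one step, so the late dimethylation next to a β-silyloxy ketone in the chosen route is not needed, and no seven-membered ring has to be closed by a slow radical step. Against it, A3 is made away from the west half: it is racemic unless the cycloaddition is made enantioselective, and ring C must then be built between two hindered pieces with a14 (tertiary carbinol) and a30 set late and under no obvious control from either half. The diene terminus carrying two methyls must also bond to a β-carbon next to a quaternary centre, which is the most demanding version of this cycloaddition. On ring E itself this alternative is the stronger one. The chosen route offers instead growth of rings D and E on an enantiopure tricycle, so that a18 and a26 are relayed from a14 and a30, and it needs only benzoic acid for ring E.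

**Alternative 2:** The a5–a6 bond is disconnected, with a3–a11 re-formed in the precursor. In the forward direction the alkoxide of bicyclic vinyl carbinol A4 undergoes an anionic oxy-Cope rearrangement and opens to the cis-fused A/B octalone A5 (a3 ketone, a11=a32 alkene). In its favour, the cis A/B fusion and quaternary a6 are enforced by the bridged framework rather than by facial selectivity, which is firmer than the hydrogenation in step 4 of the chosen route. Against it, it solves only rings A and B, which the chosen route reaches by a classical annulation in five steps. A4 needs its own cycloaddition, an endo-vinyl carbinol and an enantioselective entry. Ring C would then have to be annulated onto a trisubstituted alkene next to quaternary a6 with a32–H syn to the a6 methyl, and rings D and E, the real problem, are untouched. The chosen route offers a shorter west half, an aromatic ring C that becomes the enone in one operation, and a key step aimed at ring D.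

**Alternative 3:** Ring B is disconnected at a6–a8 and a11–a32. In the forward direction the 14-membered E,E,Z-triene A6 undergoes a transannular Diels–Alder reaction to give the tricyclic ketone A7 with a9=a10. In its favour, all four ring B stereocentres follow from alkene geometry in one suprafacial step, so the all-cis relationship is dictated rather than dependent on an equilibrium (step 8) and a cuprate addition (step 9); on this point it is stronger. Against it, A6 requires three geometrically defined alkenes, two of them trisubstituted, and a macrocyclisation. The cycloaddition must form two quaternary carbons (a6, a11) at once, and a3 alone must control the face across the ring. A7 is still only the west half. The chosen route reaches the same tricycle in nine steps from a commercial tetralone and keeps the risk for ring D.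

Key step: step 21

Assumption: the a28 carbinol formed in step 13 is carried as a mixture of epimers through 20–23 (left open in their SMILES), because step 17 oxidises it.

## Route

**Step 1**
Reactants: 1 6-methoxy-3,4-dihydronaphthalen-2(1H)-one
Product: 3 rac-6-methoxy-1-methyl-3,4-dihydronaphthalen-2(1H)-one, via pyrrolidine enamine 2 (not isolated)
Conditions: pyrrolidine, PhMe, reflux (−H2O); MeI, MeCN, 60 °C; H2O, 60 °C
Reagents that add atoms: iodomethane, CI; water, O
Why: Stork enamine alkylation: the enamine conjugated with the arene is methylated once at C1, which avoids the over-alkylation of base-mediated methylation; hydrolysis returns the ketone.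

**Step 2**
Reactants: 3 rac-6-methoxy-1-methyl-3,4-dihydronaphthalen-2(1H)-one; 4 pent-1-en-3-one
Product: 7 (R)-6-methoxy-1-methyl-1-(3-oxopentyl)-3,4-dihydronaphthalen-2(1H)-one, via imine 5 (not isolated), via Michael adduct imine 6 (not isolated)
Conditions: (R)-1-phenylethylamine, TsOH (cat.), PhMe, reflux (−H2O); 4, THF, rt to 40 °C; 20% aq AcOH, rt
Reagents that add atoms: water, O
Why: Deracemising Michael addition of a chiral imine (d'Angelo type): both enantiomers of 3 react through the more substituted secondary enamine, which adds to 4 on the face anti to the phenyl group with internal proton transfer. By analogy with the (S)-amine/2-methylcyclohexanone case, the (R)-amine should give the (R) quaternary carbon a6.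

**Step 3**
Reactants: 7 (R)-6-methoxy-1-methyl-1-(3-oxopentyl)-3,4-dihydronaphthalen-2(1H)-one
Product: 8 (4aS)-7-methoxy-1,4a-dimethyl-4,4a,9,10-tetrahydrophenanthren-2(3H)-one
Conditions: NaOMe, MeOH, reflux
Reagents that add atoms: none
Why: Intramolecular aldol condensation (second half of a Robinson annulation) of the ethyl ketone onto the tetralone carbonyl closes ring A as the conjugated enone; a6 is not touched.

**Step 4**
Reactants: 8 (4aS)-7-methoxy-1,4a-dimethyl-4,4a,9,10-tetrahydrophenanthren-2(3H)-one
Product: 9 (1S,4aS,10aR)-7-methoxy-1,4a-dimethyl-3,4,4a,9,10,10a-hexahydrophenanthren-2(1H)-one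
Conditions: H2 (3 atm), Pd/C, KOH (cat.), EtOH, rt
Reagents that add atoms: none
Why: Heterogeneous hydrogenation of an enone of the 4a-methyl octalone / 4-en-3-one steroid type, which in basic medium takes hydrogen mainly on the face of the angular methyl and so should give the cis A/B fusion (a8–H syn to the a6 methyl). The a33 centre formed with it is erased in step 5.

**Step 5**
Reactants: 9 (1S,4aS,10aR)-7-methoxy-1,4a-dimethyl-3,4,4a,9,10,10a-hexahydrophenanthren-2(1H)-one
Product: 10 (4aS,10aS)-7-methoxy-1,1,4a-trimethyl-3,4,4a,9,10,10a-hexahydrophenanthren-2(1H)-one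
Conditions: KOtBu, t-BuOH–THF, rt; MeI
Reagents that add atoms: iodomethane, CI
Why: Thermodynamic enolate alkylation: the cis-fused ketone enolises towards the more substituted a33, and methylation there completes the gem-dimethyl group.

**Step 6**
Reactants: 10 (4aS,10aS)-7-methoxy-1,1,4a-trimethyl-3,4,4a,9,10,10a-hexahydrophenanthren-2(1H)-one
Product: 11 (2S,4aS,10aS)-7-methoxy-1,1,4a-trimethyl-1,2,3,4,4a,9,10,10a-octahydrophenanthren-2-ol
Conditions: (R)-2-methyl-CBS-oxazaborolidine (0.2 equiv), BH3·SMe2, THF, −20 °C; MeOH
Reagents that add atoms: none
Why: Corey–Bakshi–Shibata reduction: quaternary a33 is the large and the a4 methylene the small substituent, so the (R)-catalyst should give the (S)-carbinol, with a3–O cis to the a6 methyl, by reagent control.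

**Step 7**
Reactants: 11 (2S,4aS,10aS)-7-methoxy-1,1,4a-trimethyl-1,2,3,4,4a,9,10,10a-octahydrophenanthren-2-ol
Product: 12 (2S,4aS,10aS)-2,7-dimethoxy-1,1,4a-trimethyl-1,2,3,4,4a,9,10,10a-octahydrophenanthrene
Conditions: NaH, MeI, THF–DMF, 0 °C to rt
Reagents that add atoms: iodomethane, CI
Why: Williamson etherification of the hindered secondary alkoxide with a small electrophile; no stereocentre is involved.

**Step 8**
Reactants: 12 (2S,4aS,10aS)-2,7-dimethoxy-1,1,4a-trimethyl-1,2,3,4,4a,9,10,10a-octahydrophenanthrene
Product: 14 tricyclic enone (a14 ketone, a13=a11, a32–H syn to the a6 methyl), via dihydroanisole 13 (not isolated)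
Conditions: Li, NH3(l), THF, t-BuOH, −78 to −33 °C; MeOH; then 2 M HCl, THF–MeOH, 40 °C
Reagents that add atoms: water, O
Why: Birch reduction of the anisole ring keeps a14–OMe and the tetrasubstituted a11=a32 alkene on sp2 carbons (13); acid hydrolyses the enol ether and moves the alkene into conjugation, protonating a32 reversibly. The epimer with a31 equatorial on ring B should prevail, and because the quaternary a33 keeps a5 axial on ring B of the cis A/B bicycle, that epimer has a32–H syn to the a6 methyl.

**Step 9**
Reactants: 14 tricyclic enone
Product: 15 tricyclic ketone of rings A–C (a14 ketone, a11 methyl cis to a32–H and to the a6 methyl)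
Conditions: Me2CuLi (from CuI and MeLi), Et2O, 0 °C; aq NH4Cl
Reagents that add atoms: lithium dimethylcuprate, [Li+].C[Cu-]C
Why: Gilman 1,4-addition to a bicyclic β,β-disubstituted enone: axial attack on the ring C half-chair syn to the a32 hydrogen gives the cis B/C fusion, and the other face of a11 is also blocked 1,3-diaxially by a5.

**Step 10**
Reactants: 16 benzoic acid
Product: 17 1-methylcyclohexa-2,5-diene-1-carboxylic acid
Conditions: Li, NH3(l), THF, −78 °C; MeI; NH4Cl; aq HCl
Reagents that add atoms: iodomethane, CI
Why: Birch reductive alkylation: the dienolate dianion of 1,4-dihydrobenzoate is methylated at the carboxyl-bearing carbon, giving the skipped diene with the quaternary carbon that becomes a26.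

**Step 11**
Reactants: 17 1-methylcyclohexa-2,5-diene-1-carboxylic acid
Product: 18 (1-methylcyclohexa-2,5-dien-1-yl)methanol
Conditions: LiAlH4, THF, 0 °C to reflux; H2O, aq NaOH
Reagents that add atoms: none
Why: Hydride reduction of the acid to the neopentyl alcohol; the unconjugated diene is inert.

**Step 12**
Reactants: 18 (1-methylcyclohexa-2,5-dien-1-yl)methanol
Product: 19 1-methylcyclohexa-2,5-diene-1-carbaldehyde
Conditions: Dess–Martin periodinane, NaHCO3, CH2Cl2, 0 °C to rt
Reagents that add atoms: none
Why: Dess–Martin oxidation under buffered conditions; the aldehyde cannot enolise and is used at once as a solution.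

**Step 13**
Reactants: 15 tricyclic ketone of rings A–C; 19 1-methylcyclohexa-2,5-diene-1-carbaldehyde
Product: 20 aldol (a14 ketone; a30 bears the a28 carbinol with the 1-methylcyclohexa-2,5-dienyl group, equatorial on ring C)
Conditions: LiN(iPr)2, THF, −78 °C; 19; AcOH, −78 °C
Reagents that add atoms: none
Why: Directed aldol addition: the amide base takes the a30 proton (a13 is neopentyl, next to quaternary a11). The enolate should add to 19 anti to the axial a6 substituent on a32, which places the side chain equatorial; this is also the thermodynamic position.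

**Step 14**
Reactants: 20 aldol
Product: 21 vinyl diol (a14 tertiary alcohol axial, cis to the a11 methyl and to the a30 side chain; vinyl equatorial)
Conditions: CeCl3, CH2=CHMgBr (4 equiv), THF, −78 °C; aq NH4Cl
Reagents that add atoms: vinylmagnesium bromide, C=C[Mg]Br
Why: Organocerium 1,2-addition to a hindered, enolisable ketone: the axial a11 methyl blocks axial attack (as in 3,3,5-trimethylcyclohexanone), so vinyl should enter equatorially and leave the a14 hydroxyl axial. The low basicity of the cerium reagent at −78 °C limits retro-aldol of the aldolate.

**Step 15**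
Reactants: 21 vinyl diol
Product: 22 triol (primary a17 alcohol)
Conditions: 9-BBN (4 equiv), THF, 0 °C to rt; NaOH, H2O2, 0 °C
Reagents that add atoms: hydrogen peroxide, OO
Why: Anti-Markovnikov hydroboration–oxidation; 9-BBN adds to a terminal vinyl group far faster than to the cis-disubstituted ring alkenes.

**Step 16**
Reactants: 22 triol
Product: 23 primary tosylate
Conditions: TsCl, pyridine, CH2Cl2, 0 °C
Reagents that add atoms: p-toluenesulfonyl chloride, Cc1ccc(cc1)S(Cl)(=O)=O
Why: Selective sulfonylation of the primary hydroxyl next to a neopentyl secondary and a tertiary one.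

**Step 17**
Reactants: 23 primary tosylate
Product: 24 β-hydroxy ketone (a28 ketone, free a14 alcohol)
Conditions: Dess–Martin periodinane, NaHCO3, CH2Cl2, rt
Reagents that add atoms: none
Why: Dess–Martin oxidation of the remaining secondary alcohol; the tertiary alcohol, tosylate and diene are inert, and the buffered medium avoids retro-aldol.

**Step 18**
Reactants: 24 β-hydroxy ketone
Product: 25 a14 triethylsilyl ether
Conditions: Et3SiOTf, 2,6-lutidine, CH2Cl2, −78 to 0 °C
Reagents that add atoms: triethylsilyl trifluoromethanesulfonate, CC[Si](CC)(CC)OS(=O)(=O)C(F)(F)F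
Why: Silylation of the tertiary axial alcohol with a silyl triflate; this blocks retro-aldol opening of ring C in the later steps.

**Step 19**
Reactants: 25 a14 triethylsilyl ether
Product: 26 cyclohexa-2,5-dienone tosylate
Conditions: (pyH)2Cr2O7, t-BuOOH, Celite, PhH, rt
Reagents that add atoms: tert-butyl hydroperoxide, CC(C)(C)OO
Why: Bis-allylic oxidation of a 3,3-disubstituted cyclohexa-1,4-diene to the cross-conjugated dienone by a chromate-promoted hydroperoxide oxidation, the usual sequel to Birch reductive alkylation; the ring CH2 carries the only doubly allylic C–H bonds in 25.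

**Step 20**
Reactants: 26 cyclohexa-2,5-dienone tosylate
Product: 27 iodide (a14 OSiEt3 and CH2CH2I; a30 bears the 1-methyl-4-oxocyclohexa-2,5-dienyl ketone)
Conditions: NaI, acetone, 55 °C
Reagents that add atoms: sodium iodide, [Na+].[I-]
Why: Finkelstein displacement at the unhindered primary a17; the iodide is introduced last so that it never meets the oxidants.

**Step 21**
Reactants: 27 iodide
Product: 28 pentacyclic enedione (a22 ketone, a24=a25, a19 CH2, a28 ketone, a14 OSiEt3)
Conditions: (Me3Si)3SiH (1.3 equiv, syringe pump), AIBN (0.2 equiv), PhH (0.005 M), 80 °C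
Reagents that add atoms: none
Why: The silyl radical abstracts iodine from 27 to give the primary a17 radical, which adds to the β-carbon a18 of one enone arm in a 7-exo-trig closure of ring D; the resulting a19 α-keto radical takes hydrogen from the silane and carries the chain. The closest known chemistry is the intramolecular Giese-type radical conjugate addition that desymmetrises 4,4-disubstituted cyclohexa-2,5-dienones, mostly in 5- and 6-exo modes. The slower seven-membered closure is helped by the gauche, diequatorial a14–a16 and a30–a28 bonds on the locked ring C chair, by the quaternary carbons in the tether and by the electron-poor acceptor; the silane is a slower hydrogen donor than a tin hydride and is kept dilute. a18 is set by the tether: a17 can reach only the dienone face that carries a28, so a17 and a28 end cis on ring E (cis D/E fusion). a26 is set by the choice of arm: in a chair-like seven-membered transition state the a26 methyl, which stands perpendicular to the dienone plane, should sit on the side of the axial a30 hydrogen while the flat unreacted arm faces the a31 methylene, and this gives the a26 configuration of 28. The step needs this arm selectivity and needs cyclisation to outrun direct reduction; the first rests on the rigid ring C chair fixed by a14 and a30, the second on dilution.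

**Step 22**
Reactants: 28 pentacyclic enedione
Product: 30 a19 gem-dimethyl enedione, via monomethyl enone 29 (not isolated)
Conditions: LiN(SiMe3)2, THF, −78 °C; MeI; then LiN(SiMe3)2, DMPU, MeI, −78 to −40 °C
Reagents that add atoms: iodomethane, CI
Why: Kinetic α'-enolate alkylation of the enone, carried out twice: a26 is quaternary, so no γ-deprotonation is possible. The bulky amide should take the accessible a19 protons rather than the hindered a30 methine, whose enolate would expel the a14 silyloxy group.

**Step 23**
Reactants: 30 a19 gem-dimethyl enedione
Product: 31 saturated diketone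
Conditions: H2 (1 atm), Pd/C, EtOAc, rt
Reagents that add atoms: none
Why: Heterogeneous hydrogenation of the cis-disubstituted enone alkene; no stereocentre is formed, and the ketones and silyl ether are untouched.

**Step 24**
Reactants: 31 saturated diketone
Product: 32 a22 alcohol (hydroxyl cis to a28), a14 silyl ether
Conditions: NaBH4, MeOH–THF, −20 to 0 °C
Reagents that add atoms: none
Why: Borohydride reduces the less hindered a22 ketone (a28 lies between quaternary a26 and tertiary a30). In the ring E chair with a28 axial, hydride should attack a22 axially, away from the axial a19 methyl, to give the equatorial alcohol, as with 4,4-dimethyl-3-keto triterpenoids.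

**Step 25**
Reactants: 32 a22 alcohol
Product: 33 CNP0259231.1
Conditions: HF·pyridine, pyridine–THF, 0 °C to rt
Reagents that add atoms: none
Why: Fluoride cleavage of the tertiary triethylsilyl ether in a buffered acidic medium, which avoids base-induced retro-aldol of the β-hydroxy ketone.

## Compound list

1 | 6-methoxy-3,4-dihydronaphthalen-2(1H)-one | COc1ccc2c(c1)CCC(=O)C2 | starting material
2 | 1-(6-methoxy-3,4-dihydronaphthalen-2-yl)pyrrolidine | COc1ccc2C=C(N3CCCC3)CCc2c1 | intermediate
3 | rac-6-methoxy-1-methyl-3,4-dihydronaphthalen-2(1H)-one | COc1ccc2c(c1)CCC(=O)C2C | intermediate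
4 | pent-1-en-3-one | C=CC(=O)CC | starting material
5 | imine of 3 with (R)-1-phenylethylamine (C1 epimers equilibrate) | COc1ccc2c(c1)CCC(=N[C@H](C)c1ccccc1)C2C | intermediate
6 | (R)-1-phenylethyl imine of 7 | CCC(=O)CC[C@@]1(C)C(=N[C@H](C)c2ccccc2)CCc2cc(OC)ccc21 | intermediate
7 | (R)-6-methoxy-1-methyl-1-(3-oxopentyl)-3,4-dihydronaphthalen-2(1H)-one | CCC(=O)CC[C@@]1(C)C(=O)CCc2cc(OC)ccc21 | intermediate
8 | (4aS)-7-methoxy-1,4a-dimethyl-4,4a,9,10-tetrahydrophenanthren-2(3H)-one | O=C1CC[C@@]2(C)C(CCc3cc(OC)ccc32)=C1C | intermediate
9 | (1S,4aS,10aR)-7-methoxy-1,4a-dimethyl-3,4,4a,9,10,10a-hexahydrophenanthren-2(1H)-one | O=C1CC[C@@]2(C)[C@H](CCc3cc(OC)ccc32)[C@@H]1C | intermediate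
10 | (4aS,10aS)-7-methoxy-1,1,4a-trimethyl-3,4,4a,9,10,10a-hexahydrophenanthren-2(1H)-one | O=C1CC[C@@]2(C)[C@H](CCc3cc(OC)ccc32)C1(C)C | intermediate
11 | (2S,4aS,10aS)-7-methoxy-1,1,4a-trimethyl-1,2,3,4,4a,9,10,10a-octahydrophenanthren-2-ol | O[C@H]1CC[C@@]2(C)[C@H](CCc3cc(OC)ccc32)C1(C)C | intermediate
12 | (2S,4aS,10aS)-2,7-dimethoxy-1,1,4a-trimethyl-1,2,3,4,4a,9,10,10a-octahydrophenanthrene | CO[C@H]1CC[C@@]2(C)[C@H](CCc3cc(OC)ccc32)C1(C)C | intermediate
13 | dihydroanisole of 12 (a14 methyl enol ether a14=a30, a11=a32 alkene, a13 and a31 CH2) | CO[C@H]1CC[C@@]2(C)[C@H](CCC3=C2CC=C(OC)C3)C1(C)C | intermediate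
14 | tricyclic enone (a14 ketone, a13=a11; a32–H, a6 methyl, a8–H and a3 methoxy on one face) | CO[C@H]1CC[C@@]2(C)[C@H](CCC3=CC(=O)CC[C@H]32)C1(C)C | intermediate
15 | tricyclic ketone of rings A–C (a14 ketone; a6 methyl, a8–H, a32–H, a11 methyl all cis) | CO[C@H]1CC[C@@]2(C)[C@H](CC[C@@]3(C)CC(=O)CC[C@H]32)C1(C)C | intermediate
16 | benzoic acid | OC(=O)c1ccccc1 | starting material
17 | 1-methylcyclohexa-2,5-diene-1-carboxylic acid | CC1(C(=O)O)C=CCC=C1 | intermediate
18 | (1-methylcyclohexa-2,5-dien-1-yl)methanol | CC1(CO)C=CCC=C1 | intermediate
19 | 1-methylcyclohexa-2,5-diene-1-carbaldehyde | CC1(C=O)C=CCC=C1 | intermediate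
20 | aldol of 15 at a30 with 19 (a28 carbinol, both epimers; side chain equatorial) | CO[C@H]1CC[C@@]2(C)[C@H](CC[C@@]3(C)CC(=O)[C@H](C(O)C4(C)C=CCC=C4)C[C@H]32)C1(C)C | intermediate
21 | vinyl diol (a14 hydroxyl axial, cis to the a11 methyl and the a30 side chain) | CO[C@H]1CC[C@@]2(C)[C@H](CC[C@@]3(C)C[C@@](O)(C=C)[C@H](C(O)C4(C)C=CCC=C4)C[C@H]32)C1(C)C | intermediate
22 | triol (a14 bears CH2CH2OH) | CO[C@H]1CC[C@@]2(C)[C@H](CC[C@@]3(C)C[C@@](O)(CCO)[C@H](C(O)C4(C)C=CCC=C4)C[C@H]32)C1(C)C | intermediate
23 | primary tosylate of 22 | CO[C@H]1CC[C@@]2(C)[C@H](CC[C@@]3(C)C[C@@](O)(CCOS(=O)(=O)c4ccc(C)cc4)[C@H](C(O)C5(C)C=CCC=C5)C[C@H]32)C1(C)C | intermediate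
24 | β-hydroxy ketone (a28 ketone, a14 alcohol, tosylate) | CO[C@H]1CC[C@@]2(C)[C@H](CC[C@@]3(C)C[C@@](O)(CCOS(=O)(=O)c4ccc(C)cc4)[C@H](C(=O)C5(C)C=CCC=C5)C[C@H]32)C1(C)C | intermediate
25 | a14 triethylsilyl ether of 24 | CO[C@H]1CC[C@@]2(C)[C@H](CC[C@@]3(C)C[C@@](O[Si](CC)(CC)CC)(CCOS(=O)(=O)c4ccc(C)cc4)[C@H](C(=O)C5(C)C=CCC=C5)C[C@H]32)C1(C)C | intermediate
26 | cyclohexa-2,5-dienone tosylate | CO[C@H]1CC[C@@]2(C)[C@H](CC[C@@]3(C)C[C@@](O[Si](CC)(CC)CC)(CCOS(=O)(=O)c4ccc(C)cc4)[C@H](C(=O)C5(C)C=CC(=O)C=C5)C[C@H]32)C1(C)C | intermediate
27 | iodide, precursor of the key step | CO[C@H]1CC[C@@]2(C)[C@H](CC[C@@]3(C)C[C@@](O[Si](CC)(CC)CC)(CCI)[C@H](C(=O)C4(C)C=CC(=O)C=C4)C[C@H]32)C1(C)C | intermediate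
28 | pentacyclic enedione (ring D closed, cis D/E) | CO[C@H]1CC[C@@]2(C)[C@H](CC[C@@]3(C)C[C@@]4(O[Si](CC)(CC)CC)CC[C@@H]5CC(=O)C=C[C@]5(C)C(=O)[C@@H]4C[C@H]32)C1(C)C | intermediate
29 | a19 monomethyl enedione (a19 epimers) | CO[C@H]1CC[C@@]2(C)[C@H](CC[C@@]3(C)C[C@@]4(O[Si](CC)(CC)CC)CC[C@@H]5C(C)C(=O)C=C[C@]5(C)C(=O)[C@@H]4C[C@H]32)C1(C)C | intermediate
30 | a19 gem-dimethyl enedione | CO[C@H]1CC[C@@]2(C)[C@H](CC[C@@]3(C)C[C@@]4(O[Si](CC)(CC)CC)CC[C@@H]5C(C)(C)C(=O)C=C[C@]5(C)C(=O)[C@@H]4C[C@H]32)C1(C)C | intermediate
31 | saturated a22,a28-diketone | CO[C@H]1CC[C@@]2(C)[C@H](CC[C@@]3(C)C[C@@]4(O[Si](CC)(CC)CC)CC[C@@H]5C(C)(C)C(=O)CC[C@]5(C)C(=O)[C@@H]4C[C@H]32)C1(C)C | intermediate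
32 | a22 alcohol, a14 triethylsilyl ether | CO[C@H]1CC[C@@]2(C)[C@H](CC[C@@]3(C)C[C@@]4(O[Si](CC)(CC)CC)CC[C@@H]5C(C)(C)[C@H](O)CC[C@]5(C)C(=O)[C@@H]4C[C@H]32)C1(C)C | intermediate
33 | CNP0259231.1 | CO[C@H]1CC[C@@]2(C)[C@H](CC[C@@]3(C)C[C@@]4(O)CC[C@@H]5C(C)(C)[C@H](O)CC[C@]5(C)C(=O)[C@@H]4C[C@H]32)C1(C)C | target

## Step count and least certain steps

Total: 25 steps. Longest linear sequence: 22 steps (steps 1–9 and 13–25 from 1); the aldehyde branch (steps 10–12) adds three.

**Step 21 (key step).** Two things can fail. The primary radical may take hydrogen from the silane before the slow seven-membered closure, and it may add to the other enone arm, which would give the other cis-fused diastereomer; the arm preference rests on a conformational argument that has no close model. Fallback: from 27, displacement with NaNO2 in DMF should give the nitroethyl dienone F1. DBU in MeCN should then close ring D by a reversible intramolecular nitronate conjugate addition, giving the a17-nitro enedione F2 under thermodynamic rather than kinetic control. Radical denitration (Bu3SnH, AIBN, PhMe, 110 °C) returns to 28.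

**Step 8.** The a32 centre is set by reversible protonation, and the preference for the all-cis epimer may be modest, so an epimer mixture may result; the conformational bias of the cis A/B bicycle is the only control. Fallback: from 14 (as the epimer mixture), dehydrogenation with chloranil in refluxing t-BuOH should give the linear dienone F3, which has no a32 stereocentre. Partial hydrogenation of its a31=a32 bond (H2, Pd/CaCO3, pyridine) then delivers hydrogen to a32 kinetically, from the face away from the axial a5, and returns to 14.

**Step 4.** Hydrogen may be delivered to the face opposite the a6 methyl, giving the trans A/B fusion, and the tetrasubstituted alkene may reduce slowly. Fallback: from 8, Luche reduction (NaBH4, CeCl3·7H2O, MeOH) should give the allylic alcohol F4 with the hydroxyl cis to the a6 methyl. Hydroxyl-directed hydrogenation with [Ir(cod)(PCy3)(py)]PF6 and H2 in CH2Cl2 should then add hydrogen from that face to give the saturated alcohol F5. Dess–Martin oxidation returns to 9.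

**Step 6.** The catalyst's facial preference may be opposed by the substrate's own bias, which would erode selectivity at a3. Fallback: from 10, Li in NH3 with t-BuOH reduces ketone and arene together and should give the thermodynamically favoured (equatorial) alcohol as the dihydroanisole alcohol F6. O-methylation (NaH, MeI) gives 13, which is hydrolysed to 14 as in step 8.

**Step 19.** The cyclohexadienyl radical formed by hydrogen abstraction may fragment, losing the acyl group and aromatising the ring, and over-oxidation is possible. Fallback: from 25, a non-radical ene/[2,3] oxidation with SeO2 (cat.) and t-BuOOH in CH2Cl2 should give the dienol F7. MnO2 then oxidises it to 26.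

## Further compounds

F1 | step 21 | nitroethyl dienone (27 with NO2 in place of I) | CO[C@H]1CC[C@@]2(C)[C@H](CC[C@@]3(C)C[C@@](O[Si](CC)(CC)CC)(CC[N+](=O)[O-])[C@H](C(=O)C4(C)C=CC(=O)C=C4)C[C@H]32)C1(C)C
F2 | step 21 | a17-nitro enedione (28 with NO2 on a17, a17 epimers) | CO[C@H]1CC[C@@]2(C)[C@H](CC[C@@]3(C)C[C@@]4(O[Si](CC)(CC)CC)CC([N+](=O)[O-])[C@@H]5CC(=O)C=C[C@]5(C)C(=O)[C@@H]4C[C@H]32)C1(C)C
F3 | step 8 | linear dienone (a14 ketone, a13=a11 and a32=a31) | CO[C@H]1CC[C@@]2(C)[C@H](CCC3=CC(=O)CC=C32)C1(C)C
F4 | step 4 | allylic alcohol of 8 (a3 hydroxyl cis to the a6 methyl) | O[C@H]1CC[C@@]2(C)C(CCc3cc(OC)ccc32)=C1C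
F5 | step 4 | saturated alcohol (a3 hydroxyl, a33–H and a8–H cis to the a6 methyl) | O[C@H]1CC[C@@]2(C)[C@H](CCc3cc(OC)ccc32)[C@@H]1C
F6 | step 6 | dihydroanisole alcohol (13 with a3 hydroxyl) | O[C@H]1CC[C@@]2(C)[C@H](CCC3=C2CC=C(OC)C3)C1(C)C
F7 | step 19 | dienol (25 with hydroxyl on the ring CH2 carbon) | CO[C@H]1CC[C@@]2(C)[C@H](CC[C@@]3(C)C[C@@](O[Si](CC)(CC)CC)(CCOS(=O)(=O)c4ccc(C)cc4)[C@H](C(=O)C5(C)C=CC(O)C=C5)C[C@H]32)C1(C)C
A1 | alternative 1 | 4-methyl-3-(tert-butyldimethylsilyloxy)penta-1,3-diene | C=CC(O[Si](C)(C)C(C)(C)C)=C(C)C
A2 | alternative 1 | 3-methoxy-7-methylcyclohepta-2,6-dien-1-one | COC1=CC(=O)C(C)=CCC1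
A3 | alternative 1 | cis-fused D/E bicycle (vinylogous ester in ring D, silyl enol ether at a22) | COC1=CC(=O)[C@@]2(C)CC=C(O[Si](C)(C)C(C)(C)C)C(C)(C)[C@H]2CC1
A4 | alternative 2 | 1,3,3,5-tetramethyl-2-vinylbicyclo[2.2.2]oct-5-en-2-ol (vinyl syn to the alkene bridge) | C=C[C@]1(O)C(C)(C)[C@H]2CC[C@]1(C)C=C2C
A5 | alternative 2 | cis-fused A/B octalone (a3 ketone, a11=a32 alkene) | O=C1CC[C@@]2(C)[C@H](CCC(C)=C2)C1(C)C
A6 | alternative 3 | 14-membered E,E,Z-triene ketone | CO[C@H]1CC/C(C)=C\CCC(=O)C/C(C)=C/C=C/C1(C)C
A7 | alternative 3 | tricyclic A/B/C ketone with a9=a10 alkene | CO[C@H]1CC[C@@]2(C)[C@H](C=C[C@@]3(C)CC(=O)CC[C@H]32)C1(C)C
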